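Assumption: the target has no stereocentre and its SMILES defines no axial configuration, so it is treated as achiral and the biaryl axis is formed without stereocontrol.

## Retrosynthetic overview

1. Target 14 comes from its bis(methyl ether) 13 by hydrolysis of the two vinylogous methyl esters (quinone C–OMe to C–OH).
2. The central quinone–quinone bond of 13 is cut by an intermolecular Michael (conjugate) addition of hydroquinone 11 to quinone 10, followed by oxidation; each partner has only one free ring position.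
3. Quinone 10 (and 11 by reduction) comes from phenol 9 by para-oxidation.
4. Phenol 9 comes from a Wittig union of aldehyde 3 with phosphonium salt 5, then hydrogenation with loss of the benzyl group; 3 comes from 3,5-dimethoxy-4-methylbenzaldehyde 1.
5. No ring is built: all rings come from aromatic starting materials, and the quinone rings are unveiled by oxidation (monomer first, then both rings of the dimer).

## Route

Step 1
Reactants: 1 3,5-dimethoxy-4-methylbenzaldehyde
Product: 2 3-hydroxy-5-methoxy-4-methylbenzaldehyde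
Conditions: NaSEt (2.5 equiv), DMF, 130 °C, 3 h; then 1 M HCl
Reagents that add atoms: none
Why: SN2 O-demethylation by thiolate stops after one of the two equivalent methyl ethers because the phenoxide formed deactivates the second one, and the non-enolisable aldehyde survives.

Step 2
Reactants: 2 3-hydroxy-5-methoxy-4-methylbenzaldehyde
Product: 3 3-(benzyloxy)-5-methoxy-4-methylbenzaldehyde
Conditions: BnBr (1.1 equiv), K2CO3 (1.5 equiv), DMF, rt
Reagents that add atoms: benzyl bromide, BrCc1ccccc1
Why: Williamson ether synthesis on the only phenol masks it for the ylide step with a group that the later hydrogenation removes.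

Step 3
Reactants: 4 1-(chloromethyl)-2-methoxybenzene (2-methoxybenzyl chloride)
Product: 5 (2-methoxybenzyl)triphenylphosphonium chloride
Conditions: PPh3 (1.05 equiv), toluene, reflux, 16 h; filter the salt
Reagents that add atoms: triphenylphosphine, c1ccc(cc1)P(c1ccccc1)c1ccccc1
Why: SN2 quaternisation of PPh3 by a reactive benzylic chloride gives the crystalline Wittig salt.

Step 4
Reactants: 5 (2-methoxybenzyl)triphenylphosphonium chloride; 3 3-(benzyloxy)-5-methoxy-4-methylbenzaldehyde
Product: 7 1-(benzyloxy)-3-methoxy-2-methyl-5-[2-(2-methoxyphenyl)ethenyl]benzene (E/Z mixture), via phosphonium ylide 6 (not isolated)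
Conditions: 5 (1.2 equiv), KOtBu (1.2 equiv), THF, 0 °C, 30 min; then 3, 0 °C to rt
Reagents that add atoms: none
Why: Wittig olefination of a non-enolisable aryl aldehyde with a semi-stabilised benzylic ylide is dependable, and the E/Z ratio is irrelevant because the alkene is hydrogenated next.

Step 5
Reactants: 7 1-(benzyloxy)-3-methoxy-2-methyl-5-[2-(2-methoxyphenyl)ethenyl]benzene
Product: 9 3-methoxy-2-methyl-5-[2-(2-methoxyphenyl)ethyl]phenol, via benzyl ether bibenzyl 8 (not isolated)
Conditions: H2 (1 atm), 10% Pd/C, EtOAc/EtOH 1:1, rt, 12 h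
Reagents that add atoms: none
Why: Catalytic hydrogenation saturates the stilbene and hydrogenolyses the benzyl ether in one pot while the aryl methyl ethers are untouched.

Step 6
Reactants: 9 3-methoxy-2-methyl-5-[2-(2-methoxyphenyl)ethyl]phenol
Product: 10 3-methoxy-2-methyl-5-[2-(2-methoxyphenyl)ethyl]cyclohexa-2,5-diene-1,4-dione (a 2-methoxy-1,4-benzoquinone with one free ring CH)
Conditions: (KSO3)2NO (Fremy's salt, 2.5 equiv), aq. KH2PO4, acetone/H2O, 0 °C to rt, 2 h
Reagents that add atoms: potassium nitrosodisulfonate (Fremy's salt), [K+].[K+].[O-]S(=O)(=O)N([O])S([O-])(=O)=O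
Why: Teuber oxidation of a phenol with a free para position gives the para-quinone, exactly as in the known conversion of 3-methoxy-5-alkylphenols into 2-methoxy-6-alkylbenzoquinones.

Step 7
Reactants: 10 3-methoxy-2-methyl-5-[2-(2-methoxyphenyl)ethyl]cyclohexa-2,5-diene-1,4-dione (half of the batch)
Product: 11 3-methoxy-2-methyl-5-[2-(2-methoxyphenyl)ethyl]benzene-1,4-diol
Conditions: aq. Na2S2O4 (excess), EtOAc/H2O, rt, Ar; used directly after drying
Reagents that add atoms: none
Why: Dithionite reduction of a quinone to its hydroquinone is fast and quantitative and supplies the electron-rich Michael donor.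

Step 8
Reactants: 10 3-methoxy-2-methyl-5-[2-(2-methoxyphenyl)ethyl]cyclohexa-2,5-diene-1,4-dione; 11 3-methoxy-2-methyl-5-[2-(2-methoxyphenyl)ethyl]benzene-1,4-diol
Product: 13 4,4'-dimethoxy-5,5'-dimethyl-2,2'-bis[2-(2-methoxyphenyl)ethyl]-[bi-1,4-cyclohexadien-1-yl]-3,3',6,6'-tetrone (each quinone ring, going round from the biaryl carbon: phenethyl C, C=O, C–OMe, C–Me, C=O), via biaryl bis-hydroquinone 12 (not isolated)
Conditions: 10 (1.0 equiv), 11 (1.0 equiv), CF3CO2H (10 equiv), degassed CH2Cl2, 0 °C to rt, Ar, 16 h; evaporate; then Ag2O (6 equiv), MgSO4, CH2Cl2, rt, 1 h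
Reagents that add atoms: none
Why: Acid-catalysed intermolecular Michael addition joins the only free carbon of 11 (ortho to OH, para to OMe) to the only unsubstituted β-carbon of 10 (β to the carbonyl outside the vinylogous ester), tautomerisation gives 12 and Ag2O dehydrogenates both rings; no stereocentre is formed and the fully substituted product cannot add again.

Step 9
Reactants: 13 4,4'-dimethoxy-5,5'-dimethyl-2,2'-bis[2-(2-methoxyphenyl)ethyl]-[bi-1,4-cyclohexadien-1-yl]-3,3',6,6'-tetrone
Product: 14 4,4'-dihydroxy-5,5'-dimethyl-2,2'-bis[2-(2-methoxyphenyl)ethyl]-[bi-1,4-cyclohexadien-1-yl]-3,3',6,6'-tetrone (target)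
Conditions: 1 M aq. NaOH (6 equiv), degassed THF/MeOH 1:1, 0 °C to rt, 1–2 h; then 1 M HCl to pH 2
Reagents that add atoms: sodium hydroxide, [Na+].[OH-]
Why: Hydroxide addition–elimination at the methoxy-bearing quinone carbons (saponification of a vinylogous ester) gives the hydroxyquinones, while the two anisole methyl ethers are inert to aqueous base.

## Compound list

1 | 3,5-dimethoxy-4-methylbenzaldehyde | COc1cc(C=O)cc(OC)c1C | starting material
2 | 3-hydroxy-5-methoxy-4-methylbenzaldehyde | COc1cc(C=O)cc(O)c1C | intermediate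
3 | 3-(benzyloxy)-5-methoxy-4-methylbenzaldehyde | COc1cc(C=O)cc(OCc2ccccc2)c1C | intermediate
4 | 1-(chloromethyl)-2-methoxybenzene (2-methoxybenzyl chloride) | COc1ccccc1CCl | starting material
5 | (2-methoxybenzyl)triphenylphosphonium chloride | [Cl-].COc1ccccc1C[P+](c1ccccc1)(c1ccccc1)c1ccccc1 | intermediate
6 | (2-methoxybenzylidene)triphenylphosphorane (ylide) | COc1ccccc1C=P(c1ccccc1)(c1ccccc1)c1ccccc1 | intermediate (not isolated)
7 | 1-(benzyloxy)-3-methoxy-2-methyl-5-[2-(2-methoxyphenyl)ethenyl]benzene, E/Z mixture | COc1ccccc1C=Cc1cc(OC)c(C)c(OCc2ccccc2)c1 | intermediate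
8 | 1-(benzyloxy)-3-methoxy-2-methyl-5-[2-(2-methoxyphenyl)ethyl]benzene | COc1ccccc1CCc1cc(OC)c(C)c(OCc2ccccc2)c1 | intermediate (not isolated)
9 | 3-methoxy-2-methyl-5-[2-(2-methoxyphenyl)ethyl]phenol | COc1ccccc1CCc1cc(O)c(C)c(OC)c1 | intermediate
10 | 3-methoxy-2-methyl-5-[2-(2-methoxyphenyl)ethyl]cyclohexa-2,5-diene-1,4-dione | COC1=C(C)C(=O)C=C(CCc2ccccc2OC)C1=O | intermediate
11 | 3-methoxy-2-methyl-5-[2-(2-methoxyphenyl)ethyl]benzene-1,4-diol | COc1c(C)c(O)cc(CCc2ccccc2OC)c1O | intermediate
12 | 4,4'-dimethoxy-3,3'-dimethyl-6,6'-bis[2-(2-methoxyphenyl)ethyl]-[1,1'-biphenyl]-2,2',5,5'-tetrol | COc1ccccc1CCc1c(O)c(OC)c(C)c(O)c1-c1c(CCc2ccccc2OC)c(O)c(OC)c(C)c1O | intermediate (not isolated)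
13 | 4,4'-dimethoxy-5,5'-dimethyl-2,2'-bis[2-(2-methoxyphenyl)ethyl]-[bi-1,4-cyclohexadien-1-yl]-3,3',6,6'-tetrone | COc1ccccc1CCC1=C(C2=C(CCc3ccccc3OC)C(=O)C(OC)=C(C)C2=O)C(=O)C(C)=C(OC)C1=O | intermediate
14 | 4,4'-dihydroxy-5,5'-dimethyl-2,2'-bis[2-(2-methoxyphenyl)ethyl]-[bi-1,4-cyclohexadien-1-yl]-3,3',6,6'-tetrone | COc1ccccc1CCC1=C(C2=C(CCc3ccccc3OC)C(=O)C(O)=C(C)C2=O)C(=O)C(C)=C(O)C1=O | target

## Summary

Total step count: 9.
Longest linear sequence: 8 steps (1 → 2 → 3 → 7 → 9 → 10 → 11 → 13 → 14, steps 1, 2, 4, 5, 6, 7, 8, 9); step 3 is a one-step side branch.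

Three steps most likely to fail:

**Step 8 (Michael coupling of 10 with 11).** The new bond is flanked by four ortho substituents. Quinone/hydroquinone redox exchange can stall conversion, although unreacted monomer returns as 10 after the Ag2O step and can be recycled. Stronger acid risks cyclodehydration of the 2-hydroxybiaryl to a dibenzofuran. Fallback, setting out from 11: exhaustive O-methylation (Me2SO4, K2CO3, acetone) gives 1,3,4-trimethoxy-2-methyl-5-[2-(2-methoxyphenyl)ethyl]benzene F1. Iodination at the single free position of its trioxygenated ring (N-iodosuccinimide, cat. CF3CO2H, MeCN, 0 °C) gives 1-iodo-2,4,5-trimethoxy-3-methyl-6-[2-(2-methoxyphenyl)ethyl]benzene F2. Ullmann homocoupling (activated Cu powder, DMF, 150 °C) gives 2,2',4,4',5,5'-hexamethoxy-3,3'-dimethyl-6,6'-bis[2-(2-methoxyphenyl)ethyl]-1,1'-biphenyl F3. Oxidative demethylation of both para-dimethoxy rings with (NH4)2Ce(NO3)6 in MeCN/H2O at 0 °C then comes back to the route at 13.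

**Step 9 (double hydrolysis of 13).** The biquinone may degrade in base, for example by benzylic tautomerisation to quinone methides, before both hindered methoxy groups are displaced. Fallback, setting out from 10: hydrolyse the vinylogous ester at the monomer stage (aq. HClO4, dioxane, rt) to 2-hydroxy-3-methyl-6-[2-(2-methoxyphenyl)ethyl]-1,4-benzoquinone F4. Reduce half of it with aq. Na2S2O4 to 3-methyl-6-[2-(2-methoxyphenyl)ethyl]benzene-1,2,4-triol F5. Join the two halves by the same acid-mediated conjugate addition (CF3CO2H, degassed CH2Cl2) to give 3,3'-dimethyl-6,6'-bis[2-(2-methoxyphenyl)ethyl]-[1,1'-biphenyl]-2,2',4,4',5,5'-hexol F6. Oxidation of F6 with Ag2O (or air) comes back to the route at 14 with no late hydrolysis.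

**Step 6 (Teuber oxidation of 9).** The para position is flanked by OMe and the side chain, so ortho-quinone formation or over-oxidation may lower the yield. Fallback, setting out from 9: azo coupling with 4-sulfobenzenediazonium chloride (from sulfanilic acid, NaNO2, HCl) in aq. NaOH at 0 °C gives 4-[(E)-{4-hydroxy-2-methoxy-3-methyl-6-[2-(2-methoxyphenyl)ethyl]phenyl}diazenyl]benzenesulfonic acid F7. Reductive cleavage with aq. Na2S2O4 gives 4-amino-3-methoxy-2-methyl-5-[2-(2-methoxyphenyl)ethyl]phenol F8. Oxidation with aq. FeCl3 via the quinone imine comes back to the route at 10.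

## Further compounds

F1 | step 8 | 1,3,4-trimethoxy-2-methyl-5-[2-(2-methoxyphenyl)ethyl]benzene | COc1ccccc1CCc1cc(OC)c(C)c(OC)c1OC
F2 | step 8 | 1-iodo-2,4,5-trimethoxy-3-methyl-6-[2-(2-methoxyphenyl)ethyl]benzene | COc1ccccc1CCc1c(I)c(OC)c(C)c(OC)c1OC
F3 | step 8 | 2,2',4,4',5,5'-hexamethoxy-3,3'-dimethyl-6,6'-bis[2-(2-methoxyphenyl)ethyl]-1,1'-biphenyl | COc1ccccc1CCc1c(OC)c(OC)c(C)c(OC)c1-c1c(CCc2ccccc2OC)c(OC)c(OC)c(C)c1OC
F4 | step 9 | 2-hydroxy-3-methyl-6-[2-(2-methoxyphenyl)ethyl]-1,4-benzoquinone | COc1ccccc1CCC1=CC(=O)C(C)=C(O)C1=O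
F5 | step 9 | 3-methyl-6-[2-(2-methoxyphenyl)ethyl]benzene-1,2,4-triol | COc1ccccc1CCc1cc(O)c(C)c(O)c1O
F6 | step 9 | 3,3'-dimethyl-6,6'-bis[2-(2-methoxyphenyl)ethyl]-[1,1'-biphenyl]-2,2',4,4',5,5'-hexol | COc1ccccc1CCc1c(O)c(O)c(C)c(O)c1-c1c(CCc2ccccc2OC)c(O)c(O)c(C)c1O
F7 | step 6 | 4-[(E)-{4-hydroxy-2-methoxy-3-methyl-6-[2-(2-methoxyphenyl)ethyl]phenyl}diazenyl]benzenesulfonic acid | COc1ccccc1CCc1cc(O)c(C)c(OC)c1/N=N/c1ccc(cc1)S(O)(=O)=O
F8 | step 6 | 4-amino-3-methoxy-2-methyl-5-[2-(2-methoxyphenyl)ethyl]phenol | COc1ccccc1CCc1cc(O)c(C)c(OC)c1N
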